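**Plan**

1. Cuts: (a) the σ-bond C3–C1' between the cyclopropane and the C19 tetraenyl arm, giving a C3-metalated cyclopropane and an (E)-vinyl iodide; (b) the ring bonds C1–C3 and C2–C3, back to the 2,3-alkene of all-E geranylgeraniol and a CH–I unit from iodoform; (c) in the arm, C2'–CH3 and C3'–C4', back to farnesyl bromide, a silylated propyne and Me3Al.
2. Forward order: the only ring is closed first, in one step on geranylgeraniol; the C19 vinyl iodide is built in two steps; the C21 and C19 halves are joined last at C3–C1', and fluoride removes the silyl helper.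
3. Stereochemistry: C1 and C2 come from face selection by a chiral dioxaborolane bound to the zinc alkoxide of the E allylic alcohol (E geometry puts CH2OH cis to the ring CH3); C3 comes from the iodocarbenoid (iodine trans to CH2OH) and is then carried with retention through Li, Zn and Pd; the E alkenes come from the terpene feedstocks and one syn-carboalumination.
4. Enabling feature: C3 is a secondary CH of the three-membered ring, flanked by C1 and quaternary C2. Its exocyclic orbital is rich in s character, so the C3–Li and C3–Zn bonds hold configuration and the carbon transmetalates and reductively eliminates like an sp2 carbon, while β-hydride elimination would have to form a cyclopropene.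

Key step: step 5

Remark: the target is read as (1R,2R,3R), with CH2OH cis to the ring methyl and trans to the tetraenyl arm (prephytoene alcohol). Ring atoms are C1 (CH–CH2OH), C2 (quaternary) and C3 (CH bearing the arm); C1' is the first alkene carbon of the arm. All-E geranylgeraniol and (2E,6E)-farnesyl bromide are taken as commercial.

**Step 1**
Reactants: 1 (2E,6E,10E)-geranylgeraniol; 2 iodoform
Product: 4 [(1R,2S,3R)-3-iodo-2-methyl-2-[(3E,7E)-4,8,12-trimethyltrideca-3,7,11-trien-1-yl]cyclopropyl]methanol, via ethylzinc alkoxide of geranylgeraniol 3 (not isolated)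
Conditions: 1, Et2Zn (1.0 equiv), CH2Cl2, 0 °C; (4S,5S)-2-butyl-N,N,N',N'-tetramethyl-1,3,2-dioxaborolane-4,5-dicarboxamide (1.2 equiv); then EtZnCHI2 (from Et2Zn + 2, 1:1, 2 equiv), CH2Cl2, −40 → 0 °C; aq. NH4Cl
Reagents that add atoms: none
Why: Simmons–Smith-type iodocyclopropanation of an allylic alcohol with an α-iodozinc carbenoid: zinc alkoxide 3, held by the chiral dioxaborolane, should deliver the CHI unit to one face of the neighbouring 2,3-alkene only, which sets C1 and C2 (the E geometry puts CH2OH cis to the ring methyl), while the iodine that stays on the carbenoid carbon turns away from the bulky alkoxide–boronate complex and should end trans to CH2OH and cis to the trienyl chain at C3; the three remote alkenes carry no directing group and should stay untouched.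

**Step 2**
Reactants: 4 [(1R,2S,3R)-3-iodo-2-methyl-2-[(3E,7E)-4,8,12-trimethyltrideca-3,7,11-trien-1-yl]cyclopropyl]methanol
Product: 5 tert-butyl{[(1R,2S,3R)-3-iodo-2-methyl-2-[(3E,7E)-4,8,12-trimethyltrideca-3,7,11-trien-1-yl]cyclopropyl]methoxy}dimethylsilane
Conditions: TBSCl, imidazole, DMF, 23 °C
Reagents that add atoms: tert-butyldimethylsilyl chloride, CC(C)(C)[Si](C)(C)Cl
Why: Standard silylation of a primary alcohol with an imidazole-activated silyl chloride; it removes the acidic proton before the iodine–lithium exchange and creates no stereocentre.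

**Step 3**
Reactants: 6 (2E,6E)-farnesyl bromide; 7 1-(trimethylsilyl)propyne
Product: 10 (5E,9E)-6,10,14-trimethylpentadeca-5,9,13-trien-1-yne, via 3-(trimethylsilyl)prop-2-yn-1-yllithium 8 (not isolated), via C-silylated enyne 9 (not isolated)
Conditions: 7, n-BuLi, THF, −78 °C; 6, −78 → 0 °C; then MeOH (excess), K2CO3 (cat.), 23 °C
Reagents that add atoms: none
Why: Propargylic lithiation of the silyl-capped propyne and SN2 alkylation on the primary allylic bromide (the silyl group blocks the acetylenic terminus and disfavours the allenyl product, and the 2E,6E geometry is not touched), followed by methanolysis of the alkynyl C–Si bond in the same flask.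

**Step 4**
Reactants: 10 (5E,9E)-6,10,14-trimethylpentadeca-5,9,13-trien-1-yne
Product: 12 (1E,5E,9E)-1-iodo-2,6,10,14-tetramethylpentadeca-1,5,9,13-tetraene, via (E)-alkenyldimethylalane 11 (not isolated)
Conditions: Me3Al (2.5 equiv), Cp2ZrCl2 (0.25 equiv), CH2Cl2, 0 → 23 °C; then I2, THF, −30 → 0 °C
Reagents that add atoms: trimethylaluminium, C[Al](C)C; iodine, II
Why: Negishi zirconium-catalysed carboalumination: syn addition of CH3–Al across the terminal alkyne with methyl on the internal carbon gives (E)-alkenylalane 11, and iodinolysis of the C–Al bond with retention gives the E vinyl iodide; the isolated trisubstituted alkenes are not carbometalated.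

**Step 5**
Reactants: 5 tert-butyl{[(1R,2S,3R)-3-iodo-2-methyl-2-[(3E,7E)-4,8,12-trimethyltrideca-3,7,11-trien-1-yl]cyclopropyl]methoxy}dimethylsilane; 12 (1E,5E,9E)-1-iodo-2,6,10,14-tetramethylpentadeca-1,5,9,13-tetraene
Product: 15 tert-butyldimethyl{[(1R,2R,3R)-2-methyl-3-[(1E,5E,9E)-2,6,10,14-tetramethylpentadeca-1,5,9,13-tetraen-1-yl]-2-[(3E,7E)-4,8,12-trimethyltrideca-3,7,11-trien-1-yl]cyclopropyl]methoxy}silane, via cyclopropyllithium 13 (not isolated), via cyclopropylzinc chloride 14 (not isolated)
Conditions: 5, t-BuLi (2.1 equiv), Et2O, −78 °C; ZnCl2 (1.2 equiv, THF), −78 → 0 °C; 12, Pd(PPh3)4 (5 mol %), THF, 23 → 45 °C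
Reagents that add atoms: none
Why: Iodine–lithium exchange at ring carbon C3 gives cyclopropyllithium 13, which keeps its configuration at −78 °C; ZnCl2 turns it with retention into cyclopropylzinc chloride 14; zerovalent palladium inserts into the C–I bond of 12 with retention of the E geometry, and transmetalation from zinc followed by reductive elimination forms the C3–C1' bond with retention at both carbons. The closest known reaction type is the Negishi cross-coupling of configurationally defined secondary cyclopropylzinc halides with alkenyl iodides. No ring is closed. No new stereocentre is created: C3, set in step 1, is carried over, the controlling element being the s-rich exocyclic orbital of the three-membered ring (high inversion barrier of the C3–Li and C3–Zn bonds), and the E trisubstituted alkene is the one fixed in step 4. The step needs retention at C3 and at the alkene and cross- over homo-coupling; the substrate secures this because iodine trans to CH2OTBS leaves no chelated or eliminative pathway for the carbanion, β-hydride elimination from cyclopropyl–palladium would have to give a cyclopropene, and the silyl ether and the isolated trisubstituted alkenes are inert to the organometallics at low temperature. In one operation it joins the C21 and C19 halves and delivers the complete carbon skeleton with all three ring stereocentres and all seven alkenes in place.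

**Step 6**
Reactants: 15 tert-butyldimethyl{[(1R,2R,3R)-2-methyl-3-[(1E,5E,9E)-2,6,10,14-tetramethylpentadeca-1,5,9,13-tetraen-1-yl]-2-[(3E,7E)-4,8,12-trimethyltrideca-3,7,11-trien-1-yl]cyclopropyl]methoxy}silane
Product: 16 [(1R,2R,3R)-2-methyl-3-[(1E,5E,9E)-2,6,10,14-tetramethylpentadeca-1,5,9,13-tetraen-1-yl]-2-[(3E,7E)-4,8,12-trimethyltrideca-3,7,11-trien-1-yl]cyclopropyl]methanol
Conditions: TBAF, THF, 0 → 23 °C
Reagents that add atoms: none
Why: Fluoride-induced cleavage of the Si–O bond (desilylation driven by the strong Si–F bond) frees the primary alcohol without touching the vinylcyclopropane or the alkenes.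

**Compound list**

1 | (2E,6E,10E)-geranylgeraniol | CC(C)=CCC/C(C)=C/CC/C(C)=C/CC/C(C)=C/CO | starting material
2 | iodoform | IC(I)I | starting material
3 | ethylzinc alkoxide of geranylgeraniol (not isolated) | CC(C)=CCC/C(C)=C/CC/C(C)=C/CC/C(C)=C/CO[Zn]CC | intermediate
4 | [(1R,2S,3R)-3-iodo-2-methyl-2-[(3E,7E)-4,8,12-trimethyltrideca-3,7,11-trien-1-yl]cyclopropyl]methanol (iodine trans to CH2OH and ring CH3, cis to the trienyl chain) | I[C@@H]1[C@@H](CO)[C@]1(C)CC/C=C(\C)CC/C=C(\C)CCC=C(C)C | intermediate
5 | tert-butyl{[(1R,2S,3R)-3-iodo-2-methyl-2-[(3E,7E)-4,8,12-trimethyltrideca-3,7,11-trien-1-yl]cyclopropyl]methoxy}dimethylsilane | I[C@@H]1[C@@H](CO[Si](C)(C)C(C)(C)C)[C@]1(C)CC/C=C(\C)CC/C=C(\C)CCC=C(C)C | intermediate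
6 | (2E,6E)-farnesyl bromide | CC(C)=CCC/C(C)=C/CC/C(C)=C/CBr | starting material
7 | 1-(trimethylsilyl)propyne | CC#C[Si](C)(C)C | starting material
8 | 3-(trimethylsilyl)prop-2-yn-1-yllithium (not isolated) | [Li]CC#C[Si](C)(C)C | intermediate
9 | trimethyl[(5E,9E)-6,10,14-trimethylpentadeca-5,9,13-trien-1-yn-1-yl]silane (not isolated) | CC(C)=CCC/C(C)=C/CC/C(C)=C/CCC#C[Si](C)(C)C | intermediate
10 | (5E,9E)-6,10,14-trimethylpentadeca-5,9,13-trien-1-yne | CC(C)=CCC/C(C)=C/CC/C(C)=C/CCC#C | intermediate
11 | dimethyl[(1E,5E,9E)-2,6,10,14-tetramethylpentadeca-1,5,9,13-tetraen-1-yl]alane (not isolated) | CC(C)=CCC/C(C)=C/CC/C(C)=C/CC/C(C)=C/[Al](C)C | intermediate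
12 | (1E,5E,9E)-1-iodo-2,6,10,14-tetramethylpentadeca-1,5,9,13-tetraene | CC(C)=CCC/C(C)=C/CC/C(C)=C/CC/C(C)=C/I | intermediate
13 | cyclopropyllithium from 5, lithium in place of iodine at C3, configuration retained (not isolated) | [Li][C@@H]1[C@@H](CO[Si](C)(C)C(C)(C)C)[C@]1(C)CC/C=C(\C)CC/C=C(\C)CCC=C(C)C | intermediate
14 | cyclopropylzinc chloride from 13, ZnCl at C3, configuration retained (not isolated) | Cl[Zn][C@@H]1[C@@H](CO[Si](C)(C)C(C)(C)C)[C@]1(C)CC/C=C(\C)CC/C=C(\C)CCC=C(C)C | intermediate
15 | tert-butyldimethyl{[(1R,2R,3R)-2-methyl-3-[(1E,5E,9E)-2,6,10,14-tetramethylpentadeca-1,5,9,13-tetraen-1-yl]-2-[(3E,7E)-4,8,12-trimethyltrideca-3,7,11-trien-1-yl]cyclopropyl]methoxy}silane | CC(C)=CCC/C(C)=C/CC/C(C)=C/CC/C(C)=C/[C@@H]1[C@@H](CO[Si](C)(C)C(C)(C)C)[C@]1(C)CC/C=C(\C)CC/C=C(\C)CCC=C(C)C | intermediate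
16 | [(1R,2R,3R)-2-methyl-3-[(1E,5E,9E)-2,6,10,14-tetramethylpentadeca-1,5,9,13-tetraen-1-yl]-2-[(3E,7E)-4,8,12-trimethyltrideca-3,7,11-trien-1-yl]cyclopropyl]methanol | CC(C)=CCC/C(C)=C/CC/C(C)=C/CC/C(C)=C/[C@@H]1[C@@H](CO)[C@]1(C)CC/C=C(\C)CC/C=C(\C)CCC=C(C)C | target

**Totals**

Total step count: 6. Longest linear sequence: 4 steps (steps 1, 2, 5, 6, or equally steps 3, 4, 5, 6).

**Steps most likely to fail**

Step 1. What may go wrong: incomplete control of the iodine-bearing centre (iodine delivered cis to CH2OH), halogen–zinc scrambling of the carbenoid to a gem-dizinc species that leads to iodine-free cyclopropane, or slow transfer to the trisubstituted alkene. The fallback sets out from 1 and comes back at 5; it builds the ring by an intramolecular carbene addition and sets C3 by a radical iodine transfer under steric control.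
- Acylation of 1 with bromoacetyl bromide (pyridine, CH2Cl2, 0 °C) would give geranylgeranyl bromoacetate F1.
- N,N'-ditosylhydrazine and DBU (THF, 0 °C) would convert it into geranylgeranyl diazoacetate F2.
- Slow addition of F2 to dirhodium tetrakis[methyl (5S)-2-oxopyrrolidine-5-carboxylate], Rh2(5S-MEPY)4, in refluxing CH2Cl2 should give bicyclic lactone F3 by intramolecular cyclopropanation of the 2,3-alkene; the catalyst sets C1 and C2, and the carbonyl is necessarily cis to CH2O.
- KOH in MeOH/H2O would open the lactone to potassium hydroxy-carboxylate F4; TBSCl/imidazole (DMF) would silylate both oxygens to give bis-silyl compound F5; K2CO3 in MeOH/THF/H2O would cleave only the silyl ester to give cis acid F6.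
- N-hydroxypyridine-2-thione, DCC and DMAP (CH2Cl2, dark) would give Barton ester F7. Its visible-light photolysis in the presence of a large excess of 2 (Barton iododecarboxylation) should give a C3 cyclopropyl σ-radical that inverts freely and takes iodine on the face away from CH2OTBS and the ring CH3, which erases the cis relationship and gives 5. The excess of iodine donor is needed so that iodine transfer outruns 5-exo attack of the radical on the nearby alkene.

Step 5. What may go wrong: protonation or partial epimerisation of the cyclopropyl-metal species before coupling, sluggish transmetalation of the hindered secondary zinc reagent, and homocoupling of the vinyl iodide. The fallback sets out from 12 and 5 and comes back at 15; it reverses the polarity so that no cyclopropyl carbanion is made. Miyaura borylation of 12 (B2pin2, PdCl2(PPh3)2, PPh3, KOPh, toluene, 50 °C) would give alkenyl pinacol boronate F8. Suzuki–Miyaura coupling of F8 with iodide 5 (Pd(OAc)2, PPh3, K2CO3, Bu4NCl, DMF/H2O, 90 °C) should then give 15; zerovalent palladium inserts into the cyclopropyl C–I bond with retention.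

Step 4. What may go wrong: incomplete carbometalation or protodealumination before iodinolysis, and Lewis-acid-induced isomerisation or cyclisation of the 1,5-diene array. The fallback sets out from 10 and comes back at 12; it replaces the aluminium/zirconium system by a copper-mediated syn-carbometalation. Methylcopper–MgBr2 (from MeMgBr and CuBr·SMe2, Et2O/Me2S, −45 → −25 °C) should add across the terminal alkyne with methyl on the internal carbon to give (E)-alkenylcopper F9, and iodinolysis (I2, −40 → 0 °C) with retention would give 12.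

**Further compounds**

F1 | step 1 | (2E,6E,10E)-geranylgeranyl bromoacetate | CC(C)=CCC/C(C)=C/CC/C(C)=C/CC/C(C)=C/COC(=O)CBr
F2 | step 1 | (2E,6E,10E)-geranylgeranyl diazoacetate | CC(C)=CCC/C(C)=C/CC/C(C)=C/CC/C(C)=C/COC(=O)C=[N+]=[N-]
F3 | step 1 | (1S,5R,6S)-6-methyl-6-[(3E,7E)-4,8,12-trimethyltrideca-3,7,11-trien-1-yl]-3-oxabicyclo[3.1.0]hexan-2-one | O=C1OC[C@@H]2[C@H]1[C@@]2(C)CC/C=C(\C)CC/C=C(\C)CCC=C(C)C
F4 | step 1 | potassium (1S,2S,3R)-3-(hydroxymethyl)-2-methyl-2-[(3E,7E)-4,8,12-trimethyltrideca-3,7,11-trien-1-yl]cyclopropane-1-carboxylate | [K+].[O-]C(=O)[C@H]1[C@@H](CO)[C@]1(C)CC/C=C(\C)CC/C=C(\C)CCC=C(C)C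
F5 | step 1 | tert-butyldimethylsilyl (1S,2S,3R)-3-[(tert-butyldimethylsilyloxy)methyl]-2-methyl-2-[(3E,7E)-4,8,12-trimethyltrideca-3,7,11-trien-1-yl]cyclopropane-1-carboxylate | CC(C)(C)[Si](C)(C)OC(=O)[C@H]1[C@@H](CO[Si](C)(C)C(C)(C)C)[C@]1(C)CC/C=C(\C)CC/C=C(\C)CCC=C(C)C
F6 | step 1 | (1S,2S,3R)-3-[(tert-butyldimethylsilyloxy)methyl]-2-methyl-2-[(3E,7E)-4,8,12-trimethyltrideca-3,7,11-trien-1-yl]cyclopropane-1-carboxylic acid | OC(=O)[C@H]1[C@@H](CO[Si](C)(C)C(C)(C)C)[C@]1(C)CC/C=C(\C)CC/C=C(\C)CCC=C(C)C
F7 | step 1 | 2-thioxopyridin-1(2H)-yl (1S,2S,3R)-3-[(tert-butyldimethylsilyloxy)methyl]-2-methyl-2-[(3E,7E)-4,8,12-trimethyltrideca-3,7,11-trien-1-yl]cyclopropane-1-carboxylate | S=C1C=CC=CN1OC(=O)[C@H]2[C@@H](CO[Si](C)(C)C(C)(C)C)[C@]2(C)CC/C=C(\C)CC/C=C(\C)CCC=C(C)C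
F8 | step 5 | 4,4,5,5-tetramethyl-2-[(1E,5E,9E)-2,6,10,14-tetramethylpentadeca-1,5,9,13-tetraen-1-yl]-1,3,2-dioxaborolane | CC(C)=CCC/C(C)=C/CC/C(C)=C/CC/C(C)=C/B1OC(C)(C)C(C)(C)O1
F9 | step 4 | [(1E,5E,9E)-2,6,10,14-tetramethylpentadeca-1,5,9,13-tetraen-1-yl]copper (as its MgBr2 complex) | CC(C)=CCC/C(C)=C/CC/C(C)=C/CC/C(C)=C/[Cu]
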